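**Plan** (dihydrobenzofuran numbering O1, C2, C3, C3a, C4–C7, C7a; side chain C1', C2')
1. Retrosynthetic cuts, in order: the two O-benzyl groups; C1'–H (ketone reduction); C5–C1' (aryllithium plus the Weinreb amide of O-benzyl-(S)-lactic acid); the C3 methyl back to an ester carbon; C3a–C3, traced back to the C4–C4a bond of a flavanone; C2–aryl of that flavanone (conjugate addition to a chromone).
2. Forward order: ring A acetophenone → pyranone ring of a chromone → (S)-flavanone → contraction to the dihydrofuran ring → ester to methyl → side chain on C5 → debenzylation.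
3. Enabling feature: C3 of the dihydrofuran ring carries both ring A carbon C3a and a one-carbon branch (the methyl), and O1 already ties ring A to C2. This is the pattern left by a 1,2-shift of the O1-activated carbon C3a from that branch carbon (then a ketal carbon, C4 of a chroman-4-one) to C3.
4. Stereochemistry: C2 from the chiral palladium catalyst; C3 from C2 (anti iodination, shift with inversion, giving trans); C2' from (S)-lactic acid; C1' from C2' by chelation-controlled reduction (anti).

Key step: step 4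

Assumption: the R enantiomer of the pyridine-oxazoline ligand is taken to give the 2S flavanone, by analogy with the face selectivity of this catalyst on cyclic enones; if the sense is the reverse, the S ligand is used and nothing else changes.

**Step 1**
Reactants: 1 1-(2-hydroxy-3-methoxyphenyl)ethan-1-one
Product: 2 1-(5-bromo-2-hydroxy-3-methoxyphenyl)ethan-1-one
Conditions: NBS (1.05 equiv), MeCN, 0 °C to rt
Reagents that add atoms: N-bromosuccinimide, O=C1CCC(=O)N1Br
Why: Electrophilic aromatic bromination should go para to the free phenol (C5), since both ortho positions of the hydroxyl group are occupied.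

**Step 2**
Reactants: 2 1-(5-bromo-2-hydroxy-3-methoxyphenyl)ethan-1-one
Product: 4 6-bromo-8-methoxy-4H-chromen-4-one, via enaminone 3 (not isolated)
Conditions: Me2NCH(OMe)2, toluene, 100 °C; concentrate; conc. HCl, CH2Cl2, rt
Reagents that add atoms: N,N-dimethylformamide dimethyl acetal, COC(OC)N(C)C
Why: Enaminone route to chromones: the methyl ketone condenses with the amide acetal, and acid then drives 6-endo addition of the phenol to the enaminone with loss of dimethylamine.

**Step 3**
Reactants: 4 6-bromo-8-methoxy-4H-chromen-4-one; 5 [4-(benzyloxy)-3-methoxyphenyl]boronic acid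
Product: 6 (S)-2-[4-(benzyloxy)-3-methoxyphenyl]-6-bromo-8-methoxychroman-4-one
Conditions: Pd(OCOCF3)2 (5 mol %), (R)-t-BuPyOx [(R)-4-tert-butyl-2-(pyridin-2-yl)-4,5-dihydrooxazole] (6 mol %), NH4PF6 (30 mol %), H2O (5 equiv), ClCH2CH2Cl, 60 °C
Reagents that add atoms: none
Why: Asymmetric conjugate addition of an arylboronic acid to a chromone under divalent palladium catalysis (transmetalation, enantioface-selective insertion at C2, protonolysis of the palladium enolate), in which the chiral ligand sets C2, the near-neutral medium avoids retro-oxa-Michael opening of the flavanone, and the C–Br bond is left alone because no zerovalent palladium phosphine species is present.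

**Step 4**
Reactants: 6 (S)-2-[4-(benzyloxy)-3-methoxyphenyl]-6-bromo-8-methoxychroman-4-one
Product: 9 methyl (2S,3S)-2-[4-(benzyloxy)-3-methoxyphenyl]-5-bromo-7-methoxy-2,3-dihydro-1-benzofuran-3-carboxylate, via enol ether 7 (not isolated), via iodanyl ketal 8 (not isolated)
Conditions: PhI(OAc)2 (1.3 equiv), conc. H2SO4 (0.5 equiv), HC(OMe)3, 0 °C to rt
Reagents that add atoms: trimethyl orthoformate, COC(OC)OC
Why: Acid and HC(OMe)3 turn the C4 ketone into enol ether 7, the electrophile PhI(OAc)+ adds to C3 anti to the C2 aryl group while methanol caps C4 to give iodanyl ketal 8, and reductive departure of PhI from C3 is accompanied by a 1,2-shift of ring A carbon C4a from C4 to C3 through a bridged phenonium ion, after which the dimethoxycarbenium ion at the old C4 loses a methyl group to acetate and becomes the ester. The closest known reaction type is the oxidative 1,2-aryl migration of aryl ketone ketals with trivalent iodine or trivalent thallium, established as a ring contraction of flavanones and chroman-4-ones to 2,3-dihydrobenzofuran-3-carboxylates. The five-membered ring O1–C2–C3–C3a–C7a closes by 3-exo ipso attack of C4a on C3 followed by cleavage of the C4–C4a bond, that is, a suprafacial [1,2]-shift that contracts the six-membered pyranone ring. C3 is the only new stereocentre and is controlled by C2: the iodane enters trans to the aryl group and is displaced with inversion by the migrating carbon, which puts the ester carbon trans to the aryl group (2S,3S) while C2 itself is not touched. The step needs migration of ring A in preference to migration of ring B from C2 to C3 (isoflavone) and to elimination of H-2 with the iodane (flavone); in the half-chair of 8 the C2 aryl group and the C3 iodane are both equatorial, so the ring bond C4–C4a, and neither the C2–aryl nor the C2–H bond, is antiperiplanar to C3–I, the two ketal oxygens at C4 push the shift, and the oxygen O1 ortho to C4a stabilises the phenonium ion.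

**Step 5**
Reactants: 9 methyl (2S,3S)-2-[4-(benzyloxy)-3-methoxyphenyl]-5-bromo-7-methoxy-2,3-dihydro-1-benzofuran-3-carboxylate
Product: 10 [(2S,3R)-2-[4-(benzyloxy)-3-methoxyphenyl]-5-bromo-7-methoxy-2,3-dihydro-1-benzofuran-3-yl]methanol
Conditions: i-Bu2AlH (2.5 equiv), CH2Cl2, −78 to 0 °C; aq. potassium sodium tartrate
Reagents that add atoms: none
Why: Ester reduction with a Lewis-acidic, non-basic aluminium hydride should give the primary alcohol without enolising C3 (no E1cB opening of the β-aryloxy ester) and without touching the aryl bromide; the change of descriptor at C3 is a priority effect only.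

**Step 6**
Reactants: 10 [(2S,3R)-2-[4-(benzyloxy)-3-methoxyphenyl]-5-bromo-7-methoxy-2,3-dihydro-1-benzofuran-3-yl]methanol
Product: 11 [(2S,3R)-2-[4-(benzyloxy)-3-methoxyphenyl]-5-bromo-7-methoxy-2,3-dihydro-1-benzofuran-3-yl]methyl 4-methylbenzenesulfonate
Conditions: TsCl (1.3 equiv), Et3N (2 equiv), DMAP (cat.), CH2Cl2, 0 °C to rt
Reagents that add atoms: p-toluenesulfonyl chloride, Cc1ccc(cc1)S(Cl)(=O)=O
Why: Sulfonylation of the only free hydroxyl group, a primary alcohol, activates the branch carbon for hydride displacement.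

**Step 7**
Reactants: 11 [(2S,3R)-2-[4-(benzyloxy)-3-methoxyphenyl]-5-bromo-7-methoxy-2,3-dihydro-1-benzofuran-3-yl]methyl 4-methylbenzenesulfonate
Product: 12 (2S,3S)-2-[4-(benzyloxy)-3-methoxyphenyl]-5-bromo-7-methoxy-3-methyl-2,3-dihydro-1-benzofuran
Conditions: LiBHEt3 (2.5 equiv), THF, 0 °C to rt
Reagents that add atoms: none
Why: SN2 displacement of the primary tosylate by a strongly nucleophilic, weakly basic borohydride should give the methyl group without touching C3, and the aryl bromide and ethers are inert to this reagent.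

**Step 8**
Reactants: 13 (S)-2-(benzyloxy)propanoic acid
Product: 15 (S)-2-(benzyloxy)-N-methoxy-N-methylpropanamide, via acyl imidazolide 14 (not isolated)
Conditions: 1,1'-carbonyldiimidazole (1.1 equiv), CH2Cl2, 0 °C to rt; then MeNH(OMe)·HCl (1.2 equiv), rt
Reagents that add atoms: N,O-dimethylhydroxylamine hydrochloride, CNOC.Cl
Why: Amide formation through the acyl imidazolide needs no strong base, so the α-alkoxy stereocentre taken from (S)-lactic acid should be kept.

**Step 9**
Reactants: 12 (2S,3S)-2-[4-(benzyloxy)-3-methoxyphenyl]-5-bromo-7-methoxy-3-methyl-2,3-dihydro-1-benzofuran; 15 (S)-2-(benzyloxy)-N-methoxy-N-methylpropanamide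
Product: 18 (2S)-2-(benzyloxy)-1-[(2S,3S)-2-[4-(benzyloxy)-3-methoxyphenyl]-7-methoxy-3-methyl-2,3-dihydro-1-benzofuran-5-yl]propan-1-one, via aryllithium 16 (not isolated), via lithium hemiaminalate 17 (not isolated)
Conditions: n-BuLi (1.05 equiv), THF, −78 °C; then 15, −78 to −40 °C; AcOH, −78 °C
Reagents that add atoms: none
Why: Bromine–lithium exchange at C5 followed by Weinreb ketone synthesis, in which the chelated tetrahedral adduct 17 should prevent over-addition and shield the α-stereocentre from enolisation until the cold acidic quench.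

**Step 10**
Reactants: 18 (2S)-2-(benzyloxy)-1-[(2S,3S)-2-[4-(benzyloxy)-3-methoxyphenyl]-7-methoxy-3-methyl-2,3-dihydro-1-benzofuran-5-yl]propan-1-one
Product: 19 (1R,2S)-2-(benzyloxy)-1-[(2S,3S)-2-[4-(benzyloxy)-3-methoxyphenyl]-7-methoxy-3-methyl-2,3-dihydro-1-benzofuran-5-yl]propan-1-ol
Conditions: Zn(BH4)2 (1.5 equiv, solution in Et2O), Et2O, −30 to 0 °C; aq. NH4Cl
Reagents that add atoms: none
Why: Chelation-controlled reduction (Cram chelate model): zinc bridges the ketone and benzyloxy oxygens and hydride attacks from the face of the α-hydrogen, which should give the anti (erythro) 1R,2S alcohol.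

**Step 11**
Reactants: 19 (1R,2S)-2-(benzyloxy)-1-[(2S,3S)-2-[4-(benzyloxy)-3-methoxyphenyl]-7-methoxy-3-methyl-2,3-dihydro-1-benzofuran-5-yl]propan-1-ol
Product: 20 (1R,2S)-1-[(2S,3S)-2-(4-hydroxy-3-methoxyphenyl)-7-methoxy-3-methyl-2,3-dihydro-1-benzofuran-5-yl]propane-1,2-diol
Conditions: H2 (1 atm), 10% Pd/C, EtOAc, rt, stopped after uptake of 2 equiv
Reagents that add atoms: none
Why: Hydrogenolysis of the aryl benzyl ether and the alkyl benzyl ether under neutral conditions at low pressure should be much faster than cleavage of the secondary benzylic alcohol or of the cyclic benzylic ether C2–O1, so both benzyl groups fall in one step and no stereocentre is touched.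

**Compound list**
1 | 1-(2-hydroxy-3-methoxyphenyl)ethan-1-one | CC(=O)c1cccc(OC)c1O | starting material
2 | 1-(5-bromo-2-hydroxy-3-methoxyphenyl)ethan-1-one | CC(=O)c1cc(Br)cc(OC)c1O | intermediate
3 | (E)-1-(5-bromo-2-hydroxy-3-methoxyphenyl)-3-(dimethylamino)prop-2-en-1-one | CN(C)/C=C/C(=O)c1cc(Br)cc(OC)c1O | intermediate
4 | 6-bromo-8-methoxy-4H-chromen-4-one | O=c1ccoc2c(OC)cc(Br)cc12 | intermediate
5 | [4-(benzyloxy)-3-methoxyphenyl]boronic acid | COc1cc(B(O)O)ccc1OCc1ccccc1 | starting material
6 | (S)-2-[4-(benzyloxy)-3-methoxyphenyl]-6-bromo-8-methoxychroman-4-one | COc1cc([C@H]2Oc3c(OC)cc(Br)cc3C(=O)C2)ccc1OCc1ccccc1 | intermediate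
7 | (S)-2-[4-(benzyloxy)-3-methoxyphenyl]-6-bromo-4,8-dimethoxy-2H-chromene | COc1cc([C@H]2Oc3c(OC)cc(Br)cc3C(OC)=C2)ccc1OCc1ccccc1 | intermediate
8 | (2R,3R)-3-[acetoxy(phenyl)-λ3-iodanyl]-2-[4-(benzyloxy)-3-methoxyphenyl]-6-bromo-4,4,8-trimethoxychromane (aryl and iodane trans) | COc1cc([C@H]2Oc3c(OC)cc(Br)cc3C(OC)(OC)[C@@H]2I(OC(C)=O)c2ccccc2)ccc1OCc1ccccc1 | intermediate
9 | methyl (2S,3S)-2-[4-(benzyloxy)-3-methoxyphenyl]-5-bromo-7-methoxy-2,3-dihydro-1-benzofuran-3-carboxylate (trans) | COc1cc([C@H]2Oc3c(OC)cc(Br)cc3[C@@H]2C(=O)OC)ccc1OCc1ccccc1 | intermediate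
10 | [(2S,3R)-2-[4-(benzyloxy)-3-methoxyphenyl]-5-bromo-7-methoxy-2,3-dihydro-1-benzofuran-3-yl]methanol (trans) | COc1cc([C@H]2Oc3c(OC)cc(Br)cc3[C@@H]2CO)ccc1OCc1ccccc1 | intermediate
11 | [(2S,3R)-2-[4-(benzyloxy)-3-methoxyphenyl]-5-bromo-7-methoxy-2,3-dihydro-1-benzofuran-3-yl]methyl 4-methylbenzenesulfonate | COc1cc([C@H]2Oc3c(OC)cc(Br)cc3[C@@H]2COS(=O)(=O)c2ccc(C)cc2)ccc1OCc1ccccc1 | intermediate
12 | (2S,3S)-2-[4-(benzyloxy)-3-methoxyphenyl]-5-bromo-7-methoxy-3-methyl-2,3-dihydro-1-benzofuran | COc1cc([C@H]2Oc3c(OC)cc(Br)cc3[C@@H]2C)ccc1OCc1ccccc1 | intermediate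
13 | (S)-2-(benzyloxy)propanoic acid | C[C@H](OCc1ccccc1)C(=O)O | starting material
14 | (S)-2-(benzyloxy)-1-(1H-imidazol-1-yl)propan-1-one | C[C@H](OCc1ccccc1)C(=O)n1ccnc1 | intermediate
15 | (S)-2-(benzyloxy)-N-methoxy-N-methylpropanamide | C[C@H](OCc1ccccc1)C(=O)N(C)OC | intermediate
16 | [(2S,3S)-2-[4-(benzyloxy)-3-methoxyphenyl]-7-methoxy-3-methyl-2,3-dihydro-1-benzofuran-5-yl]lithium | COc1cc([C@H]2Oc3c(OC)cc([Li])cc3[C@@H]2C)ccc1OCc1ccccc1 | intermediate
17 | lithium (2S)-2-(benzyloxy)-1-[(2S,3S)-2-[4-(benzyloxy)-3-methoxyphenyl]-7-methoxy-3-methyl-2,3-dihydro-1-benzofuran-5-yl]-1-[methoxy(methyl)amino]propan-1-olate (carbinol carbon unassigned) | COc1cc([C@H]2Oc3c(OC)cc(C(O[Li])(N(C)OC)[C@H](C)OCc4ccccc4)cc3[C@@H]2C)ccc1OCc1ccccc1 | intermediate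
18 | (2S)-2-(benzyloxy)-1-[(2S,3S)-2-[4-(benzyloxy)-3-methoxyphenyl]-7-methoxy-3-methyl-2,3-dihydro-1-benzofuran-5-yl]propan-1-one | COc1cc([C@H]2Oc3c(OC)cc(C(=O)[C@H](C)OCc4ccccc4)cc3[C@@H]2C)ccc1OCc1ccccc1 | intermediate
19 | (1R,2S)-2-(benzyloxy)-1-[(2S,3S)-2-[4-(benzyloxy)-3-methoxyphenyl]-7-methoxy-3-methyl-2,3-dihydro-1-benzofuran-5-yl]propan-1-ol | COc1cc([C@H]2Oc3c(OC)cc([C@@H](O)[C@H](C)OCc4ccccc4)cc3[C@@H]2C)ccc1OCc1ccccc1 | intermediate
20 | (1R,2S)-1-[(2S,3S)-2-(4-hydroxy-3-methoxyphenyl)-7-methoxy-3-methyl-2,3-dihydro-1-benzofuran-5-yl]propane-1,2-diol | COc1cc([C@H]2Oc3c(OC)cc([C@@H](O)[C@H](C)O)cc3[C@@H]2C)ccc1O | target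

**Step count**
Total: 11 steps. Longest linear sequence: 10 steps (steps 1–7 and 9–11, from 1); step 8 is a one-step side branch.

**Steps most likely to fail**

Step 4 (key ring contraction). The iodane could be diverted into migration of the electron-rich ring B or into elimination towards the aromatised chromone, and the acid could erode configurational integrity at C2 by opening the benzylic C2–O1 bond. The fallback builds the same ester by a C–H insertion that forms the C2–C3 bond instead. It sets out from 2 and comes back at 9. O-Alkylation of 2 with 4-(benzyloxy)-3-methoxybenzyl chloride (K2CO3, DMF) should give 1-[2-{[4-(benzyloxy)-3-methoxyphenyl]methoxy}-5-bromo-3-methoxyphenyl]ethan-1-one F1. Oxidative 1,2-aryl shift of this acyclic aryl methyl ketone (PhI(OAc)2, H2SO4, HC(OMe)3) should give the methyl arylacetate F2. Diazo transfer (4-acetamidobenzenesulfonyl azide, DBU, MeCN) should give the aryldiazoacetate F3. Intramolecular carbene insertion into the benzylic ether C–H bond with Rh2(S-PTTL)4 or its enantiomer (whichever gives 2S), in toluene at low temperature, should give the cis ester methyl (2S,3R)-2-[4-(benzyloxy)-3-methoxyphenyl]-5-bromo-7-methoxy-2,3-dihydro-1-benzofuran-3-carboxylate F4. Epimerisation at C3 with NaOMe in MeOH should then lead to the trans ester 9.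

Step 3 (asymmetric conjugate addition). Protodeboronation of the electron-rich boronic acid may starve the reaction, and the 8-methoxy chromone may give insufficient enantioface selectivity. The fallback goes through a chalcone and a kinetic resolution. It sets out from 2 and comes back at 6. Claisen–Schmidt condensation of 2 with 4-(benzyloxy)-3-methoxybenzaldehyde (KOH, EtOH) should give the 2'-hydroxychalcone (E)-3-[4-(benzyloxy)-3-methoxyphenyl]-1-(5-bromo-2-hydroxy-3-methoxyphenyl)prop-2-en-1-one F5. Oxa-Michael ring closure (NaOAc, EtOH, reflux) should give the racemic flavanone F6. Asymmetric transfer hydrogenation with the enantiomer of RuCl(p-cymene)(TsDPEN) that consumes the 2R ketone faster (HCO2H/Et3N) should convert that enantiomer into the cis alcohol (2R,4R)-2-[4-(benzyloxy)-3-methoxyphenyl]-6-bromo-8-methoxychroman-4-ol F7 and leave 6, which is separated by chromatography.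

Step 7 (hydride displacement of the tosylate). E2 elimination across C3 and the branch carbon (followed by aromatisation to the benzofuran), or participation of ring A with ring expansion, could compete with direct substitution. The fallback replaces the polar displacement by a radical reduction. It sets out from 10 and comes back at 12. The Appel reaction (I2, PPh3, imidazole, CH2Cl2) should give (2S,3S)-2-[4-(benzyloxy)-3-methoxyphenyl]-5-bromo-3-(iodomethyl)-7-methoxy-2,3-dihydro-1-benzofuran F8. Reduction with Bu3SnH at high concentration (Et3B/air, toluene, rt) should then remove iodine in preference to the aryl bromine and, by fast hydrogen transfer, outrun the 1,2-aryl shift of the primary radical, giving 12.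

**Further compounds**
F1 | step 4 | 1-[2-{[4-(benzyloxy)-3-methoxyphenyl]methoxy}-5-bromo-3-methoxyphenyl]ethan-1-one | CC(=O)c1cc(Br)cc(OC)c1OCc1ccc(OCc2ccccc2)c(OC)c1
F2 | step 4 | methyl 2-[2-{[4-(benzyloxy)-3-methoxyphenyl]methoxy}-5-bromo-3-methoxyphenyl]acetate | COC(=O)Cc1cc(Br)cc(OC)c1OCc1ccc(OCc2ccccc2)c(OC)c1
F3 | step 4 | methyl 2-[2-{[4-(benzyloxy)-3-methoxyphenyl]methoxy}-5-bromo-3-methoxyphenyl]-2-diazoacetate | COC(=O)C(=[N+]=[N-])c1cc(Br)cc(OC)c1OCc1ccc(OCc2ccccc2)c(OC)c1
F4 | step 4 | methyl (2S,3R)-2-[4-(benzyloxy)-3-methoxyphenyl]-5-bromo-7-methoxy-2,3-dihydro-1-benzofuran-3-carboxylate (cis) | COc1cc([C@H]2Oc3c(OC)cc(Br)cc3[C@H]2C(=O)OC)ccc1OCc1ccccc1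
F5 | step 3 | (E)-3-[4-(benzyloxy)-3-methoxyphenyl]-1-(5-bromo-2-hydroxy-3-methoxyphenyl)prop-2-en-1-one | COc1cc(/C=C/C(=O)c2cc(Br)cc(OC)c2O)ccc1OCc1ccccc1
F6 | step 3 | racemic 2-[4-(benzyloxy)-3-methoxyphenyl]-6-bromo-8-methoxychroman-4-one | COc1cc(C2Oc3c(OC)cc(Br)cc3C(=O)C2)ccc1OCc1ccccc1
F7 | step 3 | (2R,4R)-2-[4-(benzyloxy)-3-methoxyphenyl]-6-bromo-8-methoxychroman-4-ol (cis) | COc1cc([C@@H]2Oc3c(OC)cc(Br)cc3[C@H](O)C2)ccc1OCc1ccccc1
F8 | step 7 | (2S,3S)-2-[4-(benzyloxy)-3-methoxyphenyl]-5-bromo-3-(iodomethyl)-7-methoxy-2,3-dihydro-1-benzofuran | COc1cc([C@H]2Oc3c(OC)cc(Br)cc3[C@@H]2CI)ccc1OCc1ccccc1
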